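## Structural features

Chroman numbering is used throughout (O1, C2, C3, C4, C4a, C5 to C8, C8a; ring A is the benzene ring, ring B the dihydropyran ring). Ring A is a hexasubstituted phloroglucinol. Its three oxygens are in three different states (ring ether O1 on C8a, free OH on C5, OMe on C7), and the three carbons between them carry three different carbon groups (the C4 methylene on C4a, the 3-hexanoic acid chain on C6, prenyl on C8). Ring B carries two adjacent stereocentres, C2 (S) and C3 (R), with trans methyl groups, and C4 is a plain CH2, so there is no carbonyl through which C3 could be set or equilibrated. The third stereocentre, the benzylic carbon of the side chain (R), is flanked by O5 and O7 and is separated from C2/C3 by ring A, so it has to be set on its own. Fragile points: the 5-OH/carboxylic acid pair closes to a dihydrocoumarin under acid or heat, the prenyl alkene tolerates neither strong acid nor hydrogenation, and ring A is easily oxidised. The key step exploits two features. The O1–C2(Me)–C3(Me)–C4 segment is a butane-2,3-diyl unit of local C2 symmetry held between an oxygen and a benzylic carbon. C4a lies between two oxygen-bearing carbons (C5 and C8a), so a ring A precursor with two equivalent oxygens can close ring B through either one and leave the other as the 5-OH. The real difficulty is the enantiopure trans-2,3-dimethyl ring B without any C4 handle, together with placing six different substituents around ring A.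

## Logic of the disconnections

In one sentence: ring B is made by a one-pot double SN2 annulation of 8 with 7.

18 to 17: the acyl C–O bond of the acid is cut. The carboxyl is kept as its methyl ester through the thermal step. The forward step must saponify and then acidify mildly, because O5 can relactonise.

17 to 15 (through 16): the C8–prenyl bond is cut and the prenyl group is reconnected to O5. C8 is para to O5 and both ortho carbons (C4a, C6) are blocked, so two successive [3,3] shifts deliver a normal, unrearranged prenyl group to C8 without halogenation or a metal. The demand is thermal tolerance of the ester and of all three stereocentres.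

15 to 13 (through 14): the O5–prenyl bond and the ester O–CH3 bond are cut, which reveals a six-membered lactone between O5 and the carboxyl. The lactone is both the product of the stereocentre-forming step and a protecting group for O5. The forward step must open it irreversibly, which O-alkylation of the liberated phenoxide ensures.

13 to 12: the benzylic C–H bond is cut to give the coumarin double bond. The benzylic stereocentre becomes the outcome of a catalyst-controlled conjugate hydride addition. The demand is a catalyst reactive enough for a β,β-disubstituted lactone with a peri methoxy group.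

12 to 10 + 11: the C6–C bond and the O5–acyl bond are cut. C6 is the only free position ortho to the single free OH of 10, so the regiochemistry of the forward condensation is forced by the need to lactonise.

10 to 4 + 7 (through 8 and 9): the C3–C4 and O1–C2 bonds are cut. This removes ring B and both of its stereocentres in one operation. It leaves an achiral, symmetric arene and a C2-symmetric C4 unit in which both stereocentres are bought. The demand is that the benzylic carbon reacts before oxygen, that both displacements are clean SN2 inversions at secondary carbons, and that a phenoxide can be released under basic conditions in the same flask.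

4 to 2 to 1 (through 3): the arene–CH2 bond is cut. The carbon between the two acetal-protected oxygens of 2 is the most acidic ring position, so directed metalation places the benzylic carbon exactly where C4 must be. 7 to 5 (through 6): the S–O bonds are cut, with no change at carbon.

## Other disconnections considered

Alternative 1: This is the route that comes to mind first. A carbonyl is added back at C4, ring B is cut at C4–C4a and O1–C2, and the acid chain is folded back into a coumarin. Forward: Pechmann condensation of phloroglucinol with 11 would give the coumarin A1. Friedel–Crafts acylation with tigloyl chloride and oxa-Michael closure would give the trans-2,3-dimethylchromanone A2. O-methylation, removal of the C4 carbonyl, conjugate reduction, prenylation and hydrolysis would follow. The chosen plan is preferred for three reasons. The oxa-Michael closure is reversible and C3 is enolisable, so the trans relationship is thermodynamic but the absolute configuration is not controlled, and a racemate would have to be resolved. A carbonyl would be introduced only to be removed. Acylation of A1 can occur at either free ring carbon, and three hydroxyls would have to be told apart.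

Alternative 2: Ring A itself is cut, by a Danheiser benzannulation. Forward: the pyran-fused 3-alkoxycyclobutenone A3 would open thermally to a vinylketene, add the 1-methoxyalkyne A4 in a [2+2] reaction, open again and close by 6π-electrocyclisation to give 17 with all six substituents placed. The strain-driven cascade would settle the substitution pattern completely. The stereochemical problem is only moved, however. A3 needs the same trans-dimethyl pyran to be built on a less stable bicyclic vinylogous ester, and A4 is a sensitive ynol ether with a propargylic stereocentre. Both partners would need multistep syntheses, so the route would be longer.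

Alternative 3: The same two bonds (C3–C4, O1–C2) are cut with the opposite polarity. Forward: inverse-demand hetero-Diels–Alder reaction of the o-quinone methide A5 with a (Z)-propenyl ether would give the 2-alkoxy-3-methylchroman A6. Ionisation to the oxocarbenium ion and addition of a methyl nucleophile at C2 would then give 10. Only C3 would be set in the cycloaddition, and that would need an auxiliary or an asymmetric catalyst acting on an unsubstituted, short-lived quinone methide. C2 would be set in a second event whose trans selectivity rests on a small 3-methyl group. The chosen plan has no stereo-determining choice at all, because the double inversion of a C2-symmetric unit can give only one product, and it is one step shorter.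

Key step: step 4

Assumption: the target is taken as the free hydroxy acid drawn (not its lactone), and the (S)-ligand in step 6 is assumed to give the (4R)-lactone 13; if the sense of induction is opposite, the (R)-ligand is used with no other change.

## Route

Step 1
Reactants: 1 5-methoxybenzene-1,3-diol
Product: 2 1-methoxy-3,5-bis{[2-(trimethylsilyl)ethoxy]methoxy}benzene
Conditions: NaH (2.3 equiv), SEMCl (2.3 equiv), THF/DMF, 0 °C → rt
Reagents that add atoms: 2-(trimethylsilyl)ethoxymethyl chloride, C[Si](C)(C)CCOCCl
Why: Williamson-type O-alkylation of both phenoxides; the SEM acetals are the stronger ortho-directing groups needed in step 2 and are fluoride-labile masks that release phenoxide under basic conditions in step 4.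

Step 2
Reactants: 2 1-methoxy-3,5-bis{[2-(trimethylsilyl)ethoxy]methoxy}benzene
Product: 4 tributyl{[4-methoxy-2,6-bis({[2-(trimethylsilyl)ethoxy]methoxy})phenyl]methyl}stannane, via aryllithium 3 (not isolated)
Conditions: n-BuLi (1.1 equiv), THF, 0 °C; then Bu3SnCH2I, −78 °C → rt
Reagents that add atoms: tributyl(iodomethyl)stannane, CCCC[Sn](CCCC)(CCCC)CI
Why: Directed ortho-metalation should occur at the carbon flanked by two OCH2O acetal oxygens in preference to the carbons flanked by OMe and one acetal; SN2 alkylation of the aryllithium on the primary iodide then gives a benzylstannane, a storable precursor of the benzylic carbanion.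

Step 3
Reactants: 5 (2R,3R)-butane-2,3-diol
Product: 7 (4R,5R)-4,5-dimethyl-1,3,2-dioxathiolane 2,2-dioxide, via cyclic sulfite 6 (not isolated)
Conditions: SOCl2, CH2Cl2, reflux; then RuCl3·xH2O (cat.), NaIO4, MeCN/H2O, 0 °C
Reagents that add atoms: thionyl chloride, O=S(Cl)Cl; sodium periodate, [Na+].[O-]I(=O)(=O)=O
Why: Standard two-stage cyclic sulfate synthesis (sulfite formation, then RuO4-mediated oxidation at sulfur); no C–O bond is broken, so both stereocentres of the diol are retained.

Step 4
Reactants: 4 tributyl{[4-methoxy-2,6-bis({[2-(trimethylsilyl)ethoxy]methoxy})phenyl]methyl}stannane; 7 (4R,5R)-4,5-dimethyl-1,3,2-dioxathiolane 2,2-dioxide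
Product: 10 (2S,3R)-7-methoxy-2,3-dimethyl-3,4-dihydro-2H-chromen-5-ol, via benzyllithium 8 (not isolated), via sulfate monoester 9 (not isolated)
Conditions: MeLi (1.0 equiv), THF, −78 °C; then 7, CuBr·SMe2 (10 mol %), −78 → 0 °C; then TBAF (5 equiv), H2NCH2CH2NH2, DMPU, 70 °C; aq NH4Cl
Reagents that add atoms: (4R,5R)-4,5-dimethyl-1,3,2-dioxathiolane 2,2-dioxide (compound 7), C[C@H]1OS(=O)(=O)O[C@@H]1C
Why: Tin–lithium exchange converts 4 into the benzylic carbanion 8, which should open 7 by copper-assisted SN2 attack at one of its two homotopic carbons, inverting it and fixing C3 as R, while the sulfate monoester 9 keeps the second C–O bond as a latent leaving group. Fluoride then fragments both SEM groups (loss of Me3SiF, ethene and formaldehyde, the last trapped by ethylenediamine), and one of the two equivalent phenoxides displaces the secondary sulfate in a 6-exo-tet closure of ring B, inverting that carbon and fixing C2 as S. The closest known reaction types are the opening of 1,2-cyclic sulfates by organometallic carbon nucleophiles and the double displacement of cyclic sulfates by dinucleophiles (malonate to cyclopropane, primary phosphide to phospholane, Wenker-type closures), here run with a carbon/oxygen dinucleophile. The trans relationship is inherited rather than selected, because two inversions on a C2-symmetric (R,R) unit can only give the (2S,3R) ring, whichever carbon is attacked first. The step needs C-alkylation before O-alkylation, which is secured because oxygen stays masked until fluoride is added. It needs SN2 rather than E2 at a secondary carbon, which is favoured by a soft delocalised benzylic nucleophile, low temperature and copper. It needs ring closure rather than intermolecular reaction, which is favoured because the sulfate monoester anion is inert to everything except the intramolecular phenoxide. The symmetry of the arene means that either oxygen closes the ring, and the phenoxide left over is the free 5-OH required in step 5.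

Step 5
Reactants: 10 (2S,3R)-7-methoxy-2,3-dimethyl-3,4-dihydro-2H-chromen-5-ol; 11 ethyl 3-oxohexanoate
Product: 12 (8S,9R)-5-methoxy-8,9-dimethyl-4-propyl-9,10-dihydro-2H,8H-pyrano[2,3-f]chromen-2-one
Conditions: MeSO3H, 0 °C → rt
Reagents that add atoms: ethyl 3-oxohexanoate (compound 11), CCCC(=O)CC(=O)OCC
Why: Pechmann condensation of a 3,5-dialkoxyphenol with a β-keto ester; a coumarin can only form ortho to the free OH, and C6 is the only free ortho carbon, so the side-chain carbons are placed regiospecifically while the alkyl aryl ethers and the two ring B stereocentres are inert to the acid.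

Step 6
Reactants: 12 (8S,9R)-5-methoxy-8,9-dimethyl-4-propyl-9,10-dihydro-2H,8H-pyrano[2,3-f]chromen-2-one
Product: 13 (4R,8S,9R)-5-methoxy-8,9-dimethyl-4-propyl-3,4,9,10-tetrahydro-2H,8H-pyrano[2,3-f]chromen-2-one
Conditions: Cu(OAc)2·H2O (5 mol %), (S)-DTBM-SEGPHOS (5.5 mol %), (EtO)2MeSiH (1.5 equiv), t-BuOH, toluene, 0 °C → rt
Reagents that add atoms: none
Why: Copper hydride-catalysed asymmetric 1,4-reduction of a 4-substituted coumarin, a known substrate class for this catalyst; the ligand selects the face of hydride delivery to the β-carbon and so sets the benzylic stereocentre, and t-BuOH protonates the copper enolate so that the lactone is not reduced further.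

Step 7
Reactants: 13 (4R,8S,9R)-5-methoxy-8,9-dimethyl-4-propyl-3,4,9,10-tetrahydro-2H,8H-pyrano[2,3-f]chromen-2-one
Product: 15 methyl (3R)-3-[(2S,3R)-7-methoxy-2,3-dimethyl-5-[(3-methylbut-2-en-1-yl)oxy]-3,4-dihydro-2H-chromen-6-yl]hexanoate, via sodium phenoxide ester 14 (not isolated)
Conditions: NaOMe (1.1 equiv), MeOH, 0 °C → rt; evaporate; prenyl bromide, DMF, 0 °C → rt
Reagents that add atoms: sodium methoxide, C[O-].[Na+]; 1-bromo-3-methylbut-2-ene, CC(C)=CCBr
Why: Methanolysis of the aryl lactone lies on the side of the phenoxide ester because phenoxide is the weaker base, and Williamson O-alkylation in DMF then makes the opening irreversible; the benzylic stereocentre is β to the carbonyl and not enolisable.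

Step 8
Reactants: 15 methyl (3R)-3-[(2S,3R)-7-methoxy-2,3-dimethyl-5-[(3-methylbut-2-en-1-yl)oxy]-3,4-dihydro-2H-chromen-6-yl]hexanoate
Product: 17 methyl (3R)-3-[(2S,3R)-5-hydroxy-7-methoxy-2,3-dimethyl-8-(3-methylbut-2-en-1-yl)-3,4-dihydro-2H-chromen-6-yl]hexanoate, via ortho-dienone 16 (not isolated)
Conditions: PhNEt2, 185 °C, degassed, sealed tube
Reagents that add atoms: none
Why: Para-Claisen rearrangement (aromatic Claisen, then Cope): with both ortho carbons blocked, the first [3,3] shift to the less hindered C4a gives a dienone that cannot enolise, a second [3,3] shift carries the allyl unit to C8 with its normal prenyl connectivity, and tautomerisation restores the phenol; migration through C6 would converge on the same product, and any relactonised material is opened again in step 9.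

Step 9
Reactants: 17 methyl (3R)-3-[(2S,3R)-5-hydroxy-7-methoxy-2,3-dimethyl-8-(3-methylbut-2-en-1-yl)-3,4-dihydro-2H-chromen-6-yl]hexanoate
Product: 18 (3R)-3-[(2S,3R)-5-hydroxy-7-methoxy-2,3-dimethyl-8-(3-methylbut-2-en-1-yl)-3,4-dihydro-2H-chromen-6-yl]hexanoic acid
Conditions: LiOH·H2O, THF/MeOH/H2O, rt; then 1 M HCl to pH 4–5, 0 °C
Reagents that add atoms: lithium hydroxide, [Li+].[OH-]
Why: Ester saponification; acidification only to pH 4–5 in the cold should free the acid without lactonisation onto O5 or acid-induced reaction of the prenyl group.

## Compound list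

1 | 5-methoxybenzene-1,3-diol | COc1cc(O)cc(O)c1 | starting material
2 | 1-methoxy-3,5-bis{[2-(trimethylsilyl)ethoxy]methoxy}benzene | COc1cc(OCOCC[Si](C)(C)C)cc(OCOCC[Si](C)(C)C)c1 | intermediate
3 | [4-methoxy-2,6-bis({[2-(trimethylsilyl)ethoxy]methoxy})phenyl]lithium (formed in situ) | [Li]c1c(OCOCC[Si](C)(C)C)cc(OC)cc1OCOCC[Si](C)(C)C | intermediate
4 | tributyl{[4-methoxy-2,6-bis({[2-(trimethylsilyl)ethoxy]methoxy})phenyl]methyl}stannane | CCCC[Sn](CCCC)(CCCC)Cc1c(OCOCC[Si](C)(C)C)cc(OC)cc1OCOCC[Si](C)(C)C | intermediate
5 | (2R,3R)-butane-2,3-diol | C[C@@H](O)[C@@H](C)O | starting material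
6 | (4R,5R)-4,5-dimethyl-1,3,2-dioxathiolane 2-oxide (formed in situ) | C[C@H]1OS(=O)O[C@@H]1C | intermediate
7 | (4R,5R)-4,5-dimethyl-1,3,2-dioxathiolane 2,2-dioxide | C[C@H]1OS(=O)(=O)O[C@@H]1C | intermediate
8 | {[4-methoxy-2,6-bis({[2-(trimethylsilyl)ethoxy]methoxy})phenyl]methyl}lithium (formed in situ) | [Li]Cc1c(OCOCC[Si](C)(C)C)cc(OC)cc1OCOCC[Si](C)(C)C | intermediate
9 | lithium (2R,3R)-4-[4-methoxy-2,6-bis({[2-(trimethylsilyl)ethoxy]methoxy})phenyl]-3-methylbutan-2-yl sulfate (formed in situ) | [Li+].C[C@@H](OS(=O)(=O)[O-])[C@H](C)Cc1c(OCOCC[Si](C)(C)C)cc(OC)cc1OCOCC[Si](C)(C)C | intermediate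
10 | (2S,3R)-7-methoxy-2,3-dimethyl-3,4-dihydro-2H-chromen-5-ol | COc1cc(O)c2c(c1)O[C@@H](C)[C@H](C)C2 | intermediate
11 | ethyl 3-oxohexanoate | CCCC(=O)CC(=O)OCC | starting material
12 | (8S,9R)-5-methoxy-8,9-dimethyl-4-propyl-9,10-dihydro-2H,8H-pyrano[2,3-f]chromen-2-one | CCCC1=CC(=O)Oc2c1c(OC)cc1c2C[C@@H](C)[C@H](C)O1 | intermediate
13 | (4R,8S,9R)-5-methoxy-8,9-dimethyl-4-propyl-3,4,9,10-tetrahydro-2H,8H-pyrano[2,3-f]chromen-2-one | CCC[C@@H]1CC(=O)Oc2c1c(OC)cc1c2C[C@@H](C)[C@H](C)O1 | intermediate
14 | sodium (2S,3R)-6-[(3R)-1-methoxy-1-oxohexan-3-yl]-7-methoxy-2,3-dimethyl-3,4-dihydro-2H-chromen-5-olate (formed in situ) | [Na+].CCC[C@H](CC(=O)OC)c1c([O-])c2c(cc1OC)O[C@@H](C)[C@H](C)C2 | intermediate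
15 | methyl (3R)-3-[(2S,3R)-7-methoxy-2,3-dimethyl-5-[(3-methylbut-2-en-1-yl)oxy]-3,4-dihydro-2H-chromen-6-yl]hexanoate | CCC[C@H](CC(=O)OC)c1c(OCC=C(C)C)c2c(cc1OC)O[C@@H](C)[C@H](C)C2 | intermediate
16 | methyl (3R)-3-[(2S,3R)-7-methoxy-2,3-dimethyl-4a-(2-methylbut-3-en-2-yl)-5-oxo-3,4,4a,5-tetrahydro-2H-chromen-6-yl]hexanoate (C4a epimers, formed in situ) | CCC[C@H](CC(=O)OC)C1=C(OC)C=C2O[C@@H](C)[C@H](C)CC2(C(C)(C)C=C)C1=O | intermediate
17 | methyl (3R)-3-[(2S,3R)-5-hydroxy-7-methoxy-2,3-dimethyl-8-(3-methylbut-2-en-1-yl)-3,4-dihydro-2H-chromen-6-yl]hexanoate | CCC[C@H](CC(=O)OC)c1c(O)c2c(c(CC=C(C)C)c1OC)O[C@@H](C)[C@H](C)C2 | intermediate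
18 | (3R)-3-[(2S,3R)-5-hydroxy-7-methoxy-2,3-dimethyl-8-(3-methylbut-2-en-1-yl)-3,4-dihydro-2H-chromen-6-yl]hexanoic acid | CCC[C@H](CC(=O)O)c1c(O)c2c(c(CC=C(C)C)c1OC)O[C@@H](C)[C@H](C)C2 | target

## Step count and least certain steps

Total steps: 9. Longest linear sequence: 8 (steps 1, 2 and 4 to 9, from 1); step 3 is a one-step side branch from 5.

Step 4 (key step). The most likely failure is E2 elimination of 7 by the basic benzylic anion 8 in competition with SN2 attack at a secondary carbon. The second is a slow closure of 9, since a sulfate monoester is only a modest leaving group; this would leave the electron-rich bis-phenoxide exposed to formaldehyde capture and air oxidation. The fallback sets out from 4 and comes back at 10. 8, generated as in step 4, would instead open (2R,3R)-2,3-dimethyloxirane, which is far less prone to base-induced elimination. Inversion at the attacked carbon would give (2R,3R)-4-[4-methoxy-2,6-bis({[2-(trimethylsilyl)ethoxy]methoxy})phenyl]-3-methylbutan-2-ol F1. TBAF with ethylenediamine would remove both SEM groups to give 2-[(2R,3R)-3-hydroxy-2-methylbutyl]-5-methoxybenzene-1,3-diol F2. An intramolecular Mitsunobu etherification (PPh3, DIAD, THF) would then close ring B with inversion at the carbinol carbon and give 10. The C–O bond is thus formed by redox activation of an alcohol instead of by sulfate displacement, at the cost of two extra steps.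

Step 2. The most likely failure is iodine–lithium exchange between 3 and the iodomethylstannane instead of C-alkylation, which would return protonated 2 and scrambled products. The fallback sets out from 2 and comes back at 4. 3 would be formylated with DMF to 4-methoxy-2,6-bis({[2-(trimethylsilyl)ethoxy]methoxy})benzaldehyde F3. Reduction with NaBH4 would give [4-methoxy-2,6-bis({[2-(trimethylsilyl)ethoxy]methoxy})phenyl]methanol F4. MsCl/LiCl/collidine would give 2-(chloromethyl)-5-methoxy-1,3-bis{[2-(trimethylsilyl)ethoxy]methoxy}benzene F5, used crude because it ionises easily. Displacement with Bu3SnLi would give 4. The tin is then introduced as a nucleophile on a benzylic electrophile instead of as an electrophile on the aryllithium.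

Step 6. The most likely failures are incomplete conversion and insufficient or reversed facial selectivity, because the β-carbon is disubstituted, electron-rich and hindered by the peri methoxy group. The fallback sets out from 10, bypasses 12 and comes back at 13. An iminium-catalysed Friedel–Crafts alkylation/hemiacetalisation of 10 with (E)-hex-2-enal (α,α-diphenylprolinol trimethylsilyl ether of the appropriate configuration, benzoic acid, toluene) would give (4R,8S,9R)-5-methoxy-8,9-dimethyl-4-propyl-3,4,9,10-tetrahydro-2H,8H-pyrano[2,3-f]chromen-2-ol F6 as an anomeric mixture. Oxidation with Ag2CO3 on Celite would give 13. The stereocentre is then made by C–C bond formation to the arene instead of by hydride delivery.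

Step 8. The most likely failure is loss of the prenyl group as isoprene from the congested dienone 16, or return to the ether, in competition with the second [3,3] shift. The fallback sets out from 13 and arrives at 18. Bromination of 13 with NBS in MeCN at 0 °C at the only free aromatic position would give (4R,8S,9R)-6-bromo-5-methoxy-8,9-dimethyl-4-propyl-3,4,9,10-tetrahydro-2H,8H-pyrano[2,3-f]chromen-2-one F7. Suzuki–Miyaura coupling with 3-methylbut-2-enylboronic acid pinacol ester (Pd(OAc)2, SPhos, K3PO4, THF/H2O) would give (4R,8S,9R)-5-methoxy-8,9-dimethyl-6-(3-methylbut-2-en-1-yl)-4-propyl-3,4,9,10-tetrahydro-2H,8H-pyrano[2,3-f]chromen-2-one F8. LiOH followed by acidification to pH 4–5 would give 18. The prenyl group is then attached by cross-coupling instead of by sigmatropic transfer from O5.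

## Further compounds

F1 | step 4 | (2R,3R)-4-[4-methoxy-2,6-bis({[2-(trimethylsilyl)ethoxy]methoxy})phenyl]-3-methylbutan-2-ol | C[C@@H](O)[C@H](C)Cc1c(OCOCC[Si](C)(C)C)cc(OC)cc1OCOCC[Si](C)(C)C
F2 | step 4 | 2-[(2R,3R)-3-hydroxy-2-methylbutyl]-5-methoxybenzene-1,3-diol | C[C@@H](O)[C@H](C)Cc1c(O)cc(OC)cc1O
F3 | step 2 | 4-methoxy-2,6-bis({[2-(trimethylsilyl)ethoxy]methoxy})benzaldehyde | O=Cc1c(OCOCC[Si](C)(C)C)cc(OC)cc1OCOCC[Si](C)(C)C
F4 | step 2 | [4-methoxy-2,6-bis({[2-(trimethylsilyl)ethoxy]methoxy})phenyl]methanol | OCc1c(OCOCC[Si](C)(C)C)cc(OC)cc1OCOCC[Si](C)(C)C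
F5 | step 2 | 2-(chloromethyl)-5-methoxy-1,3-bis{[2-(trimethylsilyl)ethoxy]methoxy}benzene | ClCc1c(OCOCC[Si](C)(C)C)cc(OC)cc1OCOCC[Si](C)(C)C
F6 | step 6 | (4R,8S,9R)-5-methoxy-8,9-dimethyl-4-propyl-3,4,9,10-tetrahydro-2H,8H-pyrano[2,3-f]chromen-2-ol (anomeric mixture) | CCC[C@@H]1CC(O)Oc2c1c(OC)cc1c2C[C@@H](C)[C@H](C)O1
F7 | step 8 | (4R,8S,9R)-6-bromo-5-methoxy-8,9-dimethyl-4-propyl-3,4,9,10-tetrahydro-2H,8H-pyrano[2,3-f]chromen-2-one | CCC[C@@H]1CC(=O)Oc2c1c(OC)c(Br)c1c2C[C@@H](C)[C@H](C)O1
F8 | step 8 | (4R,8S,9R)-5-methoxy-8,9-dimethyl-6-(3-methylbut-2-en-1-yl)-4-propyl-3,4,9,10-tetrahydro-2H,8H-pyrano[2,3-f]chromen-2-one | CCC[C@@H]1CC(=O)Oc2c1c(OC)c(CC=C(C)C)c1c2C[C@@H](C)[C@H](C)O1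
A1 | alternative 1 | 5,7-dihydroxy-4-propyl-2H-chromen-2-one | CCCC1=CC(=O)Oc2cc(O)cc(O)c12
A2 | alternative 1 | trans-(±)-5-hydroxy-8,9-dimethyl-4-propyl-8,9-dihydro-2H,10H-pyrano[2,3-f]chromene-2,10-dione (racemate, one enantiomer drawn) | CCCC1=CC(=O)Oc2c1c(O)cc1O[C@@H](C)[C@H](C)C(=O)c21
A3 | alternative 2 | (3S,4R)-3,4-dimethyl-8-(3-methylbut-2-en-1-yl)-2-oxabicyclo[4.2.0]oct-1(8)-en-7-one (C6 epimers) | C[C@@H]1OC2=C(CC=C(C)C)C(=O)C2C[C@H]1C
A4 | alternative 2 | methyl (3R)-3-(methoxyethynyl)hexanoate | CCC[C@H](CC(=O)OC)C#COC
A5 | alternative 3 | 3-hydroxy-5-methoxy-6-methylidenecyclohexa-2,4-dien-1-one | C=C1C(=O)C=C(OC)C=C1O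
A6 | alternative 3 | (3R)-2-ethoxy-7-methoxy-3-methyl-3,4-dihydro-2H-chromen-5-ol (C2 epimers) | CCOC1Oc2cc(OC)cc(O)c2C[C@H]1C
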